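**Retrosynthetic overview**
- Target ⇐ its 7,4'-di-O-acetate by lipase-catalysed alcoholysis. This neutral final unmasking avoids base (chalcone ring-opening and racemisation) and acid (prenyl/phenol cyclisation to chromans).
- C2–C1' bond: diacetate ⇐ 7-acetoxy-6,8-diprenylchromone + 4-acetoxy-3-prenylphenylboronic acid by Rh/chiral bisphosphine asymmetric 1,4-addition, which sets the only stereocentre (2S).
- All three prenyl groups ⇐ aryl iodides by Stille coupling with a prenylstannane; the iodination pattern fixes the positions.
- Ring order: the A ring is bought (2,4-dihydroxyacetophenone), the C ring is closed early as a chromone (enaminone cyclisation), and the B ring (from 4-bromo-2-iodophenol) is attached last.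

Assumption: the target is the (2S)-flavanone as drawn, (2S)-7,4'-dihydroxy-6,8,3'-triprenylflavanone, and catalogue reagents (prenylstannane, chiral ligand, immobilised lipase) count as commercially available.

**Route**

Step 1
Reactants: 1, 2,4-dihydroxyacetophenone
Product: 2, 1-(2,4-dihydroxy-3,5-diiodophenyl)ethan-1-one
Conditions: I2 (0.85 equiv), HIO3 (0.45 equiv), EtOH/H2O, 40 °C
Reagents that add atoms: iodine, II; iodic acid, OI(=O)=O
Why: Electrophilic aromatic iodination goes only to C3 and C5, the two positions ortho/para to both hydroxyls, while C6 is deactivated by the acetyl group.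

Step 2
Reactants: 2, 1-(2,4-dihydroxy-3,5-diiodophenyl)ethan-1-one
Product: 3, 1-[2-hydroxy-3,5-diiodo-4-(methoxymethoxy)phenyl]ethan-1-one
Conditions: MOMCl (1.1 equiv), K2CO3, acetone, 0 °C to rt
Reagents that add atoms: chloromethyl methyl ether, COCCl
Why: Selective Williamson-type O-alkylation of the more acidic, non-chelated 4-OH; the 2-OH is hydrogen-bonded to the ketone and stays free for ring closure.

Step 3
Reactants: 3, 1-[2-hydroxy-3,5-diiodo-4-(methoxymethoxy)phenyl]ethan-1-one
Product: 4, (E)-3-(dimethylamino)-1-[2-hydroxy-3,5-diiodo-4-(methoxymethoxy)phenyl]prop-2-en-1-one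
Conditions: DMF-DMA (3 equiv), toluene, 90 °C
Reagents that add atoms: N,N-dimethylformamide dimethyl acetal, COC(OC)N(C)C
Why: Enaminone formation by condensation of the methyl ketone with the formamide acetal, the standard one-carbon homologation for chromone synthesis.

Step 4
Reactants: 4, the enaminone
Product: 5, 7-hydroxy-6,8-diiodo-4H-chromen-4-one
Conditions: 3 M HCl, MeOH, 55 °C
Reagents that add atoms: none
Why: Acid-promoted 6-endo addition–elimination (phenol O onto the enaminone β-carbon, loss of Me2NH) closes the pyranone ring, and the same acid removes the MOM acetal; no prenyl groups are present yet.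

Step 5
Reactants: 5, 7-hydroxy-6,8-diiodo-4H-chromen-4-one
Product: 6, 6,8-diiodo-4-oxo-4H-chromen-7-yl acetate
Conditions: Ac2O, pyridine, DMAP (cat.), CH2Cl2, rt
Reagents that add atoms: acetic anhydride, CC(=O)OC(C)=O
Why: DMAP-catalysed O-acylation; the acetate is chosen because it makes the chromone a better Michael acceptor than an ether would and can be removed enzymatically at the end.

Step 6
Reactants: 6, 6,8-diiodo-4-oxo-4H-chromen-7-yl acetate; 7, tributyl(3-methylbut-2-en-1-yl)stannane (2.5 equiv)
Product: 8, 6,8-bis(3-methylbut-2-en-1-yl)-4-oxo-4H-chromen-7-yl acetate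
Conditions: Pd(PPh3)4 (10 mol %), degassed DMF, 90 °C
Reagents that add atoms: tributyl(3-methylbut-2-en-1-yl)stannane (7), CC(C)=CC[Sn](CCCC)(CCCC)CCCC
Why: Double Stille coupling under neutral conditions (acetate and chromone tolerated); reductive elimination at the less hindered allyl terminus gives the linear prenyl groups.

Step 7
Reactants: 9, 4-bromo-2-iodophenol
Product: 10, 4-bromo-2-iodophenyl acetate
Conditions: Ac2O, Et3N, DMAP (cat.), CH2Cl2, rt
Reagents that add atoms: acetic anhydride, CC(=O)OC(C)=O
Why: Routine phenol acetylation, installing the same enzyme-labile group as on the A ring.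

Step 8
Reactants: 10, 4-bromo-2-iodophenyl acetate; 7, tributyl(3-methylbut-2-en-1-yl)stannane (1.05 equiv)
Product: 11, 4-bromo-2-(3-methylbut-2-en-1-yl)phenyl acetate
Conditions: Pd(PPh3)4 (5 mol %), degassed DMF, 80 °C
Reagents that add atoms: tributyl(3-methylbut-2-en-1-yl)stannane (7), CC(C)=CC[Sn](CCCC)(CCCC)CCCC
Why: Chemoselective Stille coupling; oxidative addition into C–I is much faster than into the electron-rich C–Br, so only the position ortho to oxygen is prenylated.

Step 9
Reactants: 11, 4-bromo-2-(3-methylbut-2-en-1-yl)phenyl acetate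
Product: 12, 2-(3-methylbut-2-en-1-yl)-4-(4,4,5,5-tetramethyl-1,3,2-dioxaborolan-2-yl)phenyl acetate
Conditions: B2pin2 (1.2 equiv), PdCl2(dppf) (4 mol %), KOAc, 1,4-dioxane, 85 °C
Reagents that add atoms: bis(pinacolato)diboron, CC1(C)OB(OC1(C)C)B1OC(C)(C)C(C)(C)O1
Why: Miyaura borylation with the weak base KOAc leaves the aryl acetate and the trisubstituted alkene untouched.

Step 10
Reactants: 12, the pinacol boronate
Product: 13, [4-acetoxy-3-(3-methylbut-2-en-1-yl)phenyl]boronic acid
Conditions: NaIO4 (3 equiv), THF/H2O, rt; then 1 M HCl, rt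
Reagents that add atoms: water, O
Why: Oxidative cleavage of the pinacol diol by periodate drives boronate hydrolysis to the free boronic acid (the reactive partner for Rh); periodate alone does not touch the prenyl alkene and dilute acid at rt spares the acetate.

Step 11
Reactants: 8, 6,8-bis(3-methylbut-2-en-1-yl)-4-oxo-4H-chromen-7-yl acetate; 13, [4-acetoxy-3-(3-methylbut-2-en-1-yl)phenyl]boronic acid (2.5 equiv)
Product: 14, (2S)-2-[4-acetoxy-3-(3-methylbut-2-en-1-yl)phenyl]-6,8-bis(3-methylbut-2-en-1-yl)-4-oxochroman-7-yl acetate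
Conditions: [Rh(OH)(cod)]2 (1.5 mol %), (S)-MeO-F12-BIPHEP (3.3 mol %), CH2Cl2/H2O (10:1), 25 °C, no added base
Reagents that add atoms: boronic acid 13, CC(=O)Oc1ccc(cc1CC=C(C)C)B(O)O
Why: Hayashi–Miyaura Rh(I)-catalysed asymmetric 1,4-addition, in which the electron-poor (S)-biaryl bisphosphine makes aryl-Rh insertion into the chromone C2=C3 fast at rt and shields one enantioface so the aryl group adds to C2 to give 2S; the (S)-ligand is chosen by analogy with the (S)-BINAP/Rh cyclohexenone model, so ee and sense are confirmed by chiral HPLC and CD and the equally available (R)-ligand is used if the sense is reversed.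

Step 12
Reactants: 14, the (2S)-diacetate
Product: 15, (2S)-7-hydroxy-2-[4-hydroxy-3-(3-methylbut-2-en-1-yl)phenyl]-6,8-bis(3-methylbut-2-en-1-yl)chroman-4-one (target)
Conditions: lipase (immobilised Burkholderia cepacia lipase, Amano PS-IM), n-BuOH (10 equiv), THF, 42 °C; filter off enzyme
Reagents that add atoms: none
Why: Lipase-catalysed transesterification (a serine carboxylic-ester hydrolase transfers both acetyl groups to n-butanol) cleaves the 7- and 4'-acetates, the positions lipases are known to deacylate in flavonoid acetates, at neutral pH, so C2 is not epimerised by retro-oxa-Michael opening and the ortho-prenyl phenols do not cyclise.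

**Compound list**
1 | 2,4-dihydroxyacetophenone | CC(=O)c1ccc(O)cc1O | starting material
2 | 1-(2,4-dihydroxy-3,5-diiodophenyl)ethan-1-one | CC(=O)c1cc(I)c(O)c(I)c1O | intermediate
3 | 1-[2-hydroxy-3,5-diiodo-4-(methoxymethoxy)phenyl]ethan-1-one | CC(=O)c1cc(I)c(OCOC)c(I)c1O | intermediate
4 | (E)-3-(dimethylamino)-1-[2-hydroxy-3,5-diiodo-4-(methoxymethoxy)phenyl]prop-2-en-1-one | CN(C)/C=C/C(=O)c1cc(I)c(OCOC)c(I)c1O | intermediate
5 | 7-hydroxy-6,8-diiodo-4H-chromen-4-one | O=c1ccoc2c(I)c(O)c(I)cc12 | intermediate
6 | 6,8-diiodo-4-oxo-4H-chromen-7-yl acetate | CC(=O)Oc1c(I)cc2c(=O)ccoc2c1I | intermediate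
7 | tributyl(3-methylbut-2-en-1-yl)stannane | CC(C)=CC[Sn](CCCC)(CCCC)CCCC | starting material
8 | 6,8-bis(3-methylbut-2-en-1-yl)-4-oxo-4H-chromen-7-yl acetate | CC(=O)Oc1c(CC=C(C)C)cc2c(=O)ccoc2c1CC=C(C)C | intermediate
9 | 4-bromo-2-iodophenol | Oc1ccc(Br)cc1I | starting material
10 | 4-bromo-2-iodophenyl acetate | CC(=O)Oc1ccc(Br)cc1I | intermediate
11 | 4-bromo-2-(3-methylbut-2-en-1-yl)phenyl acetate | CC(=O)Oc1ccc(Br)cc1CC=C(C)C | intermediate
12 | 2-(3-methylbut-2-en-1-yl)-4-(4,4,5,5-tetramethyl-1,3,2-dioxaborolan-2-yl)phenyl acetate | CC(=O)Oc1ccc(cc1CC=C(C)C)B1OC(C)(C)C(C)(C)O1 | intermediate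
13 | [4-acetoxy-3-(3-methylbut-2-en-1-yl)phenyl]boronic acid | CC(=O)Oc1ccc(cc1CC=C(C)C)B(O)O | intermediate
14 | (2S)-2-[4-acetoxy-3-(3-methylbut-2-en-1-yl)phenyl]-6,8-bis(3-methylbut-2-en-1-yl)-4-oxochroman-7-yl acetate | CC(C)=CCc1cc([C@@H]2CC(=O)c3cc(CC=C(C)C)c(OC(C)=O)c(CC=C(C)C)c3O2)ccc1OC(C)=O | intermediate
15 | (2S)-7-hydroxy-2-[4-hydroxy-3-(3-methylbut-2-en-1-yl)phenyl]-6,8-bis(3-methylbut-2-en-1-yl)chroman-4-one | CC(C)=CCc1cc([C@@H]2CC(=O)c3cc(CC=C(C)C)c(O)c(CC=C(C)C)c3O2)ccc1O | target

**Totals**
Total steps: 12. Longest linear sequence: 8 (steps 1–6, 11, 12); the B-ring branch is steps 7–10.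

**Steps most likely to fail, with fallbacks**
1. Step 11 (asymmetric 1,4-addition). Chromones are sluggish acceptors, and the adduct can ring-open to the chalcone or over-add. Fallback: abandon the conjugate addition and build the 2'-hydroxychalcone by Claisen–Schmidt condensation of the corresponding prenylated acetophenone and benzaldehyde. Then close the C ring by an enantioselective intramolecular oxa-Michael reaction, using a bifunctional cinchona-thiourea catalyst on the β-ketoester-activated chalcone followed by decarboxylation, or a chalcone isomerase.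
2. Step 6 (double Stille prenylation). The C8 iodide is flanked on both sides, and some branched (reverse-prenyl) product or acetate loss is possible. Fallback: build each prenyl group in two stages, by Stille allylation with allyltributylstannane (no regiochemical ambiguity) followed by olefin cross-metathesis with 2-methyl-2-butene (Grubbs II).
3. Step 12 (lipase deacetylation). The 7-acetate sits between two prenyl groups and may be a poor fit for the enzyme. Fallback: change the protecting-group plan so that the 7-oxygen is carried from compound 5 as a TBS ether through steps 6 and 11 and removed with buffered Et3N·3HF, leaving only the unhindered 4'-acetate for the lipase.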